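A leftover comes first: by 15.0 d the north run has turned 58.8 % of its partner into target, and the other 41.2 % has not appeared as target.

| flask | starting material | partner | second reagent | temperature | remark | time |
|---|---|---|---|---|---|---|
| south-east | 0.50 M | 0.50 M | 0.90 M | 20 °C | run made earlier |  |
| north | 0.50 M | 0.25 M | 0.90 M | 35 °C | run made earlier |  |
| south | 0.50 M | 0.38 M | 0.90 M | 20 °C | run made earlier |  |
| Thursday's | 0.50 M | 0.500 M | 0.900 M | 35 °C | everything together at the start | 25 d |
| Sunday's | 0.50 M (fed, over 5.0 d) | 0.500 M | 0.900 M |  | the addition at 15 °C, then warmed to 35 °C; the feed brings no volume worth counting | 25 d |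
| Monday's | 0.50 M | 0.500 M (fed, over 12 h) | 0.900 M | 35 °C | all else is in the flask from the start; the feed brings no volume worth counting | 25 d |
| Tuesday's | 0.50 M | 0.500 M (fed, over 5.0 d) | 0.900 M | 35 °C | all else is in the flask from the start; the feed brings no volume worth counting | 25 d |
| Saturday's | 0.50 M | 0.500 M | 0.900 M |  | everything together at the start at 15 °C, warmed to 35 °C at 5.0 d | 25 d |

| run | time / d | target / % |
|---|---|---|
| south-east | 4.00 | 11.2 |
| south-east | 8.00 | 23.7 |
| south-east | 15.0 | 39.4 |
| south-east | 25.0 | 51.6 |
| south-east | 50.0 | 63.9 |
| north | 3.00 | 17.5 |
| north | 6.00 | 24.1 |
| north | 10.0 | 28.3 |
| north | 12.0 | 28.4 |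
| north | 15.0 | 29.4 |
| south | 2.50 | 4.1 |
| south | 5.00 | 11.1 |
| south | 8.00 | 19.3 |
| south | 15.0 | 32.3 |
| south | 30.0 | 45.6 |

(scatter of a reading: 0.3 percentage points)

- steps thought possible: starting material + partner -> intermediate; second reagent + intermediate -> target; starting material + second reagent -> side product; partner -> decomposed reagent

* which flask leads in amount of target, in percent of the starting material charged ("all alike" within 1.5 percentage points) (Thursday's / Sunday's / Monday's / Tuesday's / Saturday's / all alike)
* how much target is there at the end, in percent of the starting material charged: Thursday's
* how much target is there at the end, in percent of the starting material charged: Sunday's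
* how much target is there at the end, in percent of the starting material charged: Monday's
* how much target is there at the end, in percent of the starting material charged: Tuesday's
* how much target is there at the end, in percent of the starting material charged: Saturday's

The steps thought possible are capture of partner by starting material to give intermediate, conversion of intermediate by second reagent to target, loss of starting material to second reagent as side product, and decay of partner by itself.

Read down the north table: target stands at 28.3 % at 10.0 d and at 29.4 % at 15.0 d, a gain of 1.1 percentage points in that stretch, so the north reading is taken as close to its end value. Partner has two exits, capture and decay, and each rate carries the partner concentration once, so it divides out of their ratio. The concentration left in that ratio is that of starting material. With f the fraction of its charge still present, the captured share is f/(f + b), where b is the capture balance, the fraction of the charge at which capture and decay run equally fast (the inverse of a selectivity factor). Taking f as 1 in the north run gives b = 0.701, which overstates it, since f falls during the run.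

Now the last rows of the south-east table: at 20 °C target reads 63.9 % of an equal partner charge and was still rising from 51.6 % at 25.0 d, so the reading b = 0.565 overstates too. It stands lower than the north reading, but the south-east run differs from the north run in partner charge as well as in temperature.

My own reckoning follows. The charges of partner and starting material are equal at 0.500 M and 0.50 M, so a share of partner, once its intermediate has gone on to target, reads as percent of starting material. With the north reading of b, Thursday's is reckoned at a share of 58.8 % for f = 1, and lower as f falls. Saturday's, with its first 5.0 d at 15 °C, should lean towards the south-east reading. Tuesday's receives its partner over 5.0 d; if f has fallen to 0.5 meanwhile, the reckoned share is 41.6 %.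

The forecast gives 52 % for Thursday's, 54 % for Sunday's, 51.5 % for Monday's, 50 % for Tuesday's and 55.5 % for Saturday's, and names Saturday's, holding that “Feeding partner gains nothing”.

The flasks give 54.7 % for Thursday's, 56.4 % for Sunday's, 53.4 % for Monday's, 43.6 % for Tuesday's and 65.0 % for Saturday's, so Saturday's leads.

    starting material + partner → intermediate (k = 0.139 M⁻¹ h⁻¹, Ea = 69.0 kJ mol⁻¹)
    second reagent + intermediate → target (k = 0.0179 M⁻¹ h⁻¹, Ea = 76.0 kJ mol⁻¹)
    starting material + second reagent → side product (k = 0.00811 M⁻¹ h⁻¹, Ea = 90.0 kJ mol⁻¹)
    partner → decomposed reagent (k = 0.0346 h⁻¹, Ea = 110 kJ mol⁻¹)
    (constants at 35 °C)

In Tuesday's, side product formation ran while partner was still being fed, with 54 % of its turnover behind it at 2.50 d, and capture had half of its turnover done by 2.45 d, which puts f near 0.490 there and gives a reckoned share of 41.1 % beside the flask's 43.6 %. In the neighbour like Tuesday's with 2.0 M of starting material, f still stood at 1.71, in units of Tuesday's charge, at 25.0 d, after the feed; that end value in the rule gives 70.9 %, and target plus intermediate took up 83.8 % of the partner charge.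

The readings were computed for an exercise, noise included.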